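**Plan**

1. The target is epicatechin-(4β→8)-epigallocatechin 3-O-gallate-(4β→8)-epicatechin-(4β→8)-catechin (units 1–4 from the top). The retrosynthesis cuts first the benzyl ethers and a C-8 bromine cap, then C-4(unit 2)–C-8(unit 3), then C-4(unit 1)–C-8(unit 2), and in unit 3 both the C-2–C-3 bond of its pyran ring and C-4(unit 3)–C-8(unit 4).
2. Enabling feature: ring A of unit 3 is a phloroglucinol ring whose O-1 can carry an oxocarbenium carbon (C-2) and whose ortho carbon C-4a can carry a vinyl ester (C-4=C-3). The array C-2=O-1(+)–C-8a=C-4a–C-4=C-3 is a 6π system, and its closure through C-2–C-3 gives the C-4 benzylic cation that also builds 4→8 bonds.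
3. Forward: an achiral aryl building block (steps 2–5) is closed to ring C of unit 3 and joined to benzylated catechin in one operation (step 6), then the helper ester is removed. Units 1 and 2 come from epicatechin and epigallocatechin by C-4 oxidation and Lewis-acid coupling; the dimeric electrophile and dimeric nucleophile are joined and all benzyl groups and the bromine cap are removed.
4. Stereochemistry: units 1, 2 and 4 come from the chiral pool. In unit 3, C-2/C-3 cis follows from the E,E geometry under disrotation, the absolute sense from a chiral counter-anion, and C-4 from anchimeric help of the 3-O-pivaloyl group. Every interflavan bond forms anti to the C-3 oxygen substituent (3,4-trans).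

Key step: step 6

Assumption: which antipode of the chiral acid leads to the 2R,3R series of unit 3 cannot be predicted with certainty; whichever gives that series is meant.

**Route**

Step 1
Reactants: 1 (+)-catechin
Product: 2 5,7,3',4'-tetra-O-benzyl-(+)-catechin
Conditions: BnBr (4.4 equiv), K2CO3, DMF, 0 °C → rt
Reagents that add atoms: benzyl bromide, BrCc1ccccc1
Why: Williamson etherification alkylates the four phenols, which are far more acidic than the secondary 3-OH, and touches no stereocenter.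

Step 2
Reactants: 3 2,4,6-trihydroxybenzaldehyde
Product: 4 4,6-bis(benzyloxy)-2-hydroxybenzaldehyde
Conditions: BnBr (2.05 equiv), K2CO3, DMF, 0 °C → rt
Reagents that add atoms: benzyl bromide, BrCc1ccccc1
Why: Williamson etherification with two equivalents of halide should take the 4-OH and one ortho OH, while the last ortho OH is held in a hydrogen bond to the formyl group and stays free.

Step 3
Reactants: 4 4,6-bis(benzyloxy)-2-hydroxybenzaldehyde; 5 3,4-bis(benzyloxy)benzaldehyde
Product: 7 [3,4-bis(benzyloxy)phenyl][3,5-bis(benzyloxy)-2-formylphenoxy]methyl pivalate (racemic at the acetal carbon), via α-chlorobenzyl pivalate 6 (not isolated)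
Conditions: 5, Me3CCOCl, ZnCl2 (cat.), CH2Cl2, 0 °C; then 4, i-Pr2NEt, 0 °C → rt
Reagents that add atoms: pivaloyl chloride, CC(C)(C)C(=O)Cl
Why: ZnCl2-catalysed addition of the acyl chloride across the aldehyde C=O gives the 1-chloroalkyl ester, whose ionisable C–Cl bond alkylates the phenol oxygen (acyloxyalkyl ether formation, as with chloromethyl pivalate), and the racemic acetal carbon becomes planar later.

Step 4
Reactants: 7 the acetal aldehyde
Product: 8 [3,4-bis(benzyloxy)phenyl]{3,5-bis(benzyloxy)-2-[(E)-2-iodovinyl]phenoxy}methyl pivalate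
Conditions: CrCl2 (6 equiv), CHI3 (2 equiv), THF/1,4-dioxane, 0 °C → rt, dark
Reagents that add atoms: iodoform, IC(I)I
Why: Takai iodo-olefination adds the geminal dichromium reagent to the aldehyde and eliminates anti to give the (E)-alkenyl iodide, as is usual for aryl aldehydes, under neutral conditions that should spare the acetal.

Step 5
Reactants: 8 the (E)-alkenyl iodide
Product: 9 (E)-2-{2,4-bis(benzyloxy)-6-[[3,4-bis(benzyloxy)phenyl](pivaloyloxy)methoxy]phenyl}vinyl pivalate
Conditions: CuI (20 mol%), 1,10-phenanthroline (40 mol%), cesium pivalate CsO2CCMe3 (2 equiv), toluene, 90 °C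
Reagents that add atoms: cesium pivalate, CC(C)(C)C(=O)[O-].[Cs+]
Why: Ullmann-type copper-catalysed C–O coupling of an alkenyl iodide with a carboxylate proceeds with retention of alkene geometry and should give the (E)-enol ester under non-acidic conditions.

Step 6
Reactants: 9 the (E)-enol pivalate acetal; 2 5,7,3',4'-tetra-O-benzyl-(+)-catechin
Product: 12 5,7,3',4'-tetra-O-benzyl-3-O-pivaloyl-epicatechin-(4β→8)-5,7,3',4'-tetra-O-benzylcatechin, via aryloxocarbenium ion 10 (not isolated), via cis-fused dioxolanylium ion 11 (not isolated)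
Conditions: 3,3'-bis(2,4,6-triisopropylphenyl)-1,1'-binaphthyl-2,2'-diyl N-triflylphosphoramide (C51H57F3NO5PS, 10 mol%, enantiomer chosen for the 2R,3R configuration of unit 3 in 12), 4 Å MS, toluene (0.01 M), −60 °C; then 2 (3 equiv), −60 → 0 °C
Reagents that add atoms: none
Why: Proposed new method: the chiral acid protonates the pivaloyloxy group of the O-aryl O-acyl acetal (the carboxylate is the better leaving group and the aryloxy group the better donor) and gives the (E)-aryloxocarbenium ion 10, whose C-2=O-1(+)–C-8a=C-4a–C-4=C-3 array is a 2-oxonia-hexatriene that closes the pyran ring through the C-2–C-3 bond by thermal 6π disrotatory electrocyclisation (6-endo with respect to the alkene); the closest known reaction types are the oxa-Povarov and Prins additions of alkenes to aryl oxocarbenium ions, chiral-acid ion-pair catalysis of benzopyrylium ions and of Nazarov electrocyclisations, and the 4β-selective arylation of 3-O-acyl flavan-4-yl cations. The aryl group on C-2 (E-oxocarbenium) and the pivaloyloxy group on C-3 (E-alkene) are both outside substituents, so disrotation must place them cis as in epicatechin, and the direction of rotation, hence the absolute configuration at C-2 and C-3, is set by the chiral phosphoramidate counter-anion of the contact ion pair. The cyclised ion is the 5,7-dioxygenated flavan-4-yl cation, which the cis pivaloyl carbonyl oxygen captures on the α-face in a five-membered anchimeric closure to give the dioxolanylium ion 11. C-8 of 2 then opens 11 at C-4 with inversion, so the new aryl group is β and trans to the C-3 oxygen. The step needs C-3 and not C-4 of the alkene to bond (secured by the much stronger cation stabilisation by the trioxygenated ring than by the acyloxy group and by the six-membered array), ring closure before intermolecular capture of 10 (secured by adding 2 only after the closure) and C-8 over C-6 attack of 2 (the usual preference of 5,7-di-O-benzylflavans, used in excess).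

Step 7
Reactants: 12 the 3-O-pivaloyl dimer
Product: 13 5,7,3',4'-tetra-O-benzylepicatechin-(4β→8)-5,7,3',4'-tetra-O-benzylcatechin (octa-O-benzyl procyanidin B1)
Conditions: i-Bu2AlH (4 equiv), CH2Cl2, −78 °C; aq. Rochelle salt
Reagents that add atoms: none
Why: Reductive cleavage of the hindered pivalate by the aluminium hydride at low temperature should free the 3-OH of the upper unit without touching benzyl ethers or stereocenters.

Step 8
Reactants: 14 (−)-epicatechin
Product: 15 5,7,3',4'-tetra-O-benzyl-(−)-epicatechin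
Conditions: BnBr (4.4 equiv), K2CO3, DMF, 0 °C → rt
Reagents that add atoms: benzyl bromide, BrCc1ccccc1
Why: Williamson etherification of the four phenols as in step 1, with the 3-OH and both stereocenters untouched.

Step 9
Reactants: 15 5,7,3',4'-tetra-O-benzyl-(−)-epicatechin
Product: 16 5,7,3',4'-tetra-O-benzyl-4β-(2-ethoxyethoxy)epicatechin
Conditions: DDQ (2 equiv), 2-ethoxyethanol (5 equiv), CH2Cl2, rt
Reagents that add atoms: 2-ethoxyethanol, CCOCCO
Why: DDQ abstracts hydride from the benzylic C-4 position activated by the 5,7-dioxygenated ring A, and the alcohol traps the cation trans to the 3-OH (established C-4 oxidation of benzylated flavan-3-ols).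

Step 10
Reactants: 16 the 4β-(2-ethoxyethoxy) ether
Product: 17 8-bromo-5,7,3',4'-tetra-O-benzyl-4β-(2-ethoxyethoxy)epicatechin
Conditions: NBS (1.05 equiv), CH2Cl2, −78 → −20 °C
Reagents that add atoms: N-bromosuccinimide, O=C1CCC(=O)N1Br
Why: Electrophilic aromatic bromination goes to C-8, the most nucleophilic position of the 5,7-di-O-benzyl ring A, and the bromine later blocks self-condensation.

Step 11
Reactants: 18 (−)-epigallocatechin
Product: 19 5,7,3',4',5'-penta-O-benzyl-(−)-epigallocatechin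
Conditions: BnBr (5.5 equiv), K2CO3, DMF, 0 °C → rt
Reagents that add atoms: benzyl bromide, BrCc1ccccc1
Why: Williamson etherification of the five phenols, with the 3-OH and both stereocenters untouched.

Step 12
Reactants: 19 penta-O-benzyl-epigallocatechin; 20 3,4,5-tris(benzyloxy)benzoic acid
Product: 21 octa-O-benzyl-(−)-epigallocatechin 3-O-gallate
Conditions: DCC, DMAP (cat.), CH2Cl2, rt
Reagents that add atoms: none
Why: Steglich esterification acylates the only free hydroxyl, the 3-OH, with retention of configuration.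

Step 13
Reactants: 17 the bromo-capped electrophile; 21 octa-O-benzyl-epigallocatechin 3-O-gallate
Product: 22 8-bromo-5,7,3',4'-tetra-O-benzylepicatechin-(4β→8)-octa-O-benzyl-epigallocatechin 3-O-gallate
Conditions: 21 (3 equiv), Me3SiOTf (0.2 equiv), CH2Cl2, −78 → −40 °C
Reagents that add atoms: none
Why: Lewis-acid ionisation of the C-4 ether gives the flavan-4-yl cation, which C-8 of the excess nucleophile attacks anti to the 3-OH and 2-aryl groups (Friedel–Crafts-type flavan coupling), setting C-4 as 4β.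

Step 14
Reactants: 22 the bromo-capped dimer
Product: 23 8-bromo-5,7,3',4'-tetra-O-benzylepicatechin-(4β→8)-4β-(2-ethoxyethoxy)-octa-O-benzyl-epigallocatechin 3-O-gallate
Conditions: DDQ (2.5 equiv), 2-ethoxyethanol (5 equiv), CH2Cl2, rt
Reagents that add atoms: 2-ethoxyethanol, CCOCCO
Why: DDQ benzylic oxidation at the only benzylic methylene, C-4 of unit 2, with trapping by the alcohol trans to the gallate, as for the monomer in step 9.

Step 15
Reactants: 23 the dimeric electrophile; 13 octa-O-benzyl procyanidin B1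
Product: 24 eicosa-O-benzyl-8-bromo tetramer [8-bromo-epicatechin-(4β→8)-epigallocatechin 3-O-gallate-(4β→8)-epicatechin-(4β→8)-catechin with all twenty phenols benzylated]
Conditions: 13 (2 equiv), Me3SiOTf (0.3 equiv), CH2Cl2, −40 → −20 °C
Reagents that add atoms: none
Why: Ionisation at C-4 of unit 2 with anchimeric help of the 3-O-galloyl carbonyl sends C-8 of the upper unit of 13, the most nucleophilic site of a dimeric nucleophile, to the β-face (3,4-trans Friedel–Crafts-type coupling), while the bromine stops self-condensation of 23.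

Step 16
Reactants: 24 the protected tetramer
Product: 25 epicatechin-(4β→8)-epigallocatechin 3-O-gallate-(4β→8)-epicatechin-(4β→8)-catechin (CNP0332815.1)
Conditions: H2 (1 atm), Pd(OH)2/C, Et3N (1.1 equiv), THF/MeOH/H2O, rt
Reagents that add atoms: none
Why: Hydrogenolysis over Pd(OH)2/C should cleave all twenty benzyl ethers and the aryl bromide (the amine takes up HBr) while the gallate ester, the interflavan bonds and all stereocenters are untouched.

**Compound list**

1 | (+)-catechin (2R,3S) | O[C@H]1Cc2c(O)cc(O)cc2O[C@@H]1c1ccc(O)c(O)c1 | starting material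
2 | 5,7,3',4'-tetra-O-benzyl-(+)-catechin | O[C@H]1Cc2c(OCc6ccccc6)cc(OCc6ccccc6)cc2O[C@@H]1c1ccc(OCc6ccccc6)c(OCc6ccccc6)c1 | intermediate
3 | 2,4,6-trihydroxybenzaldehyde | O=Cc1c(O)cc(O)cc1O | starting material
4 | 4,6-bis(benzyloxy)-2-hydroxybenzaldehyde | O=Cc1c(O)cc(OCc6ccccc6)cc1OCc6ccccc6 | intermediate
5 | 3,4-bis(benzyloxy)benzaldehyde | O=Cc1ccc(OCc6ccccc6)c(OCc6ccccc6)c1 | starting material
6 | chloro[3,4-bis(benzyloxy)phenyl]methyl pivalate (racemic, not isolated) | CC(C)(C)C(=O)OC(Cl)c1ccc(OCc6ccccc6)c(OCc6ccccc6)c1 | intermediate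
7 | [3,4-bis(benzyloxy)phenyl][3,5-bis(benzyloxy)-2-formylphenoxy]methyl pivalate (racemic) | O=Cc1c(OC(OC(=O)C(C)(C)C)c2ccc(OCc6ccccc6)c(OCc6ccccc6)c2)cc(OCc6ccccc6)cc1OCc6ccccc6 | intermediate
8 | [3,4-bis(benzyloxy)phenyl]{3,5-bis(benzyloxy)-2-[(E)-2-iodovinyl]phenoxy}methyl pivalate | I/C=C/c1c(OC(OC(=O)C(C)(C)C)c2ccc(OCc6ccccc6)c(OCc6ccccc6)c2)cc(OCc6ccccc6)cc1OCc6ccccc6 | intermediate
9 | (E)-2-{2,4-bis(benzyloxy)-6-[[3,4-bis(benzyloxy)phenyl](pivaloyloxy)methoxy]phenyl}vinyl pivalate | CC(C)(C)C(=O)O/C=C/c1c(OC(OC(=O)C(C)(C)C)c2ccc(OCc6ccccc6)c(OCc6ccccc6)c2)cc(OCc6ccccc6)cc1OCc6ccccc6 | intermediate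
10 | (E)-aryloxocarbenium ion from 9 (cation, counter-ion the chiral phosphoramidate, not isolated) | CC(C)(C)C(=O)O/C=C/c1c(/[O+]=C/c2ccc(OCc6ccccc6)c(OCc6ccccc6)c2)cc(OCc6ccccc6)cc1OCc6ccccc6 | intermediate
11 | 2,3-cis-3,4-cis-fused 2-tert-butyl-1,3-dioxolan-2-ylium ion of the tetra-O-benzyl flavan (not isolated) | c1c(OCc6ccccc6)cc(OCc6ccccc6)c2c1O[C@H](c1ccc(OCc6ccccc6)c(OCc6ccccc6)c1)[C@@H]3OC(C(C)(C)C)=[O+][C@H]23 | intermediate
12 | 5,7,3',4'-tetra-O-benzyl-3-O-pivaloyl-epicatechin-(4β→8)-5,7,3',4'-tetra-O-benzylcatechin | c1c(OCc6ccccc6)cc(OCc6ccccc6)c2c1O[C@H](c1ccc(OCc6ccccc6)c(OCc6ccccc6)c1)[C@H](OC(=O)C(C)(C)C)[C@H]2c1c(OCc6ccccc6)cc(OCc6ccccc6)c2c1O[C@H](c1ccc(OCc6ccccc6)c(OCc6ccccc6)c1)[C@@H](O)C2 | intermediate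
13 | 5,7,3',4'-tetra-O-benzylepicatechin-(4β→8)-5,7,3',4'-tetra-O-benzylcatechin (octa-O-benzyl procyanidin B1) | c1c(OCc6ccccc6)cc(OCc6ccccc6)c2c1O[C@H](c1ccc(OCc6ccccc6)c(OCc6ccccc6)c1)[C@H](O)[C@H]2c1c(OCc6ccccc6)cc(OCc6ccccc6)c2c1O[C@H](c1ccc(OCc6ccccc6)c(OCc6ccccc6)c1)[C@@H](O)C2 | intermediate
14 | (−)-epicatechin (2R,3R) | O[C@@H]1Cc2c(O)cc(O)cc2O[C@@H]1c1ccc(O)c(O)c1 | starting material
15 | 5,7,3',4'-tetra-O-benzyl-(−)-epicatechin | O[C@@H]1Cc2c(OCc6ccccc6)cc(OCc6ccccc6)cc2O[C@@H]1c1ccc(OCc6ccccc6)c(OCc6ccccc6)c1 | intermediate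
16 | 5,7,3',4'-tetra-O-benzyl-4β-(2-ethoxyethoxy)epicatechin | O[C@@H]1[C@@H](OCCOCC)c2c(OCc6ccccc6)cc(OCc6ccccc6)cc2O[C@@H]1c1ccc(OCc6ccccc6)c(OCc6ccccc6)c1 | intermediate
17 | 8-bromo-5,7,3',4'-tetra-O-benzyl-4β-(2-ethoxyethoxy)epicatechin | O[C@@H]1[C@@H](OCCOCC)c2c(OCc6ccccc6)cc(OCc6ccccc6)c(Br)c2O[C@@H]1c1ccc(OCc6ccccc6)c(OCc6ccccc6)c1 | intermediate
18 | (−)-epigallocatechin (2R,3R) | O[C@@H]1Cc2c(O)cc(O)cc2O[C@@H]1c1cc(O)c(O)c(O)c1 | starting material
19 | 5,7,3',4',5'-penta-O-benzyl-(−)-epigallocatechin | O[C@@H]1Cc2c(OCc6ccccc6)cc(OCc6ccccc6)cc2O[C@@H]1c1cc(OCc6ccccc6)c(OCc6ccccc6)c(OCc6ccccc6)c1 | intermediate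
20 | 3,4,5-tris(benzyloxy)benzoic acid | OC(=O)c1cc(OCc6ccccc6)c(OCc6ccccc6)c(OCc6ccccc6)c1 | starting material
21 | octa-O-benzyl-(−)-epigallocatechin 3-O-gallate | O=C(O[C@@H]1Cc2c(OCc6ccccc6)cc(OCc6ccccc6)cc2O[C@@H]1c1cc(OCc6ccccc6)c(OCc6ccccc6)c(OCc6ccccc6)c1)c1cc(OCc6ccccc6)c(OCc6ccccc6)c(OCc6ccccc6)c1 | intermediate
22 | 8-bromo-5,7,3',4'-tetra-O-benzylepicatechin-(4β→8)-octa-O-benzyl-epigallocatechin 3-O-gallate | O=C(O[C@@H]1Cc2c(OCc6ccccc6)cc(OCc6ccccc6)c([C@H]3c4c(OCc6ccccc6)cc(OCc6ccccc6)c(Br)c4O[C@H](c4ccc(OCc6ccccc6)c(OCc6ccccc6)c4)[C@@H]3O)c2O[C@@H]1c1cc(OCc6ccccc6)c(OCc6ccccc6)c(OCc6ccccc6)c1)c1cc(OCc6ccccc6)c(OCc6ccccc6)c(OCc6ccccc6)c1 | intermediate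
23 | 8-bromo-5,7,3',4'-tetra-O-benzylepicatechin-(4β→8)-4β-(2-ethoxyethoxy)-octa-O-benzyl-epigallocatechin 3-O-gallate | O=C(O[C@@H]1[C@@H](OCCOCC)c2c(OCc6ccccc6)cc(OCc6ccccc6)c([C@H]3c4c(OCc6ccccc6)cc(OCc6ccccc6)c(Br)c4O[C@H](c4ccc(OCc6ccccc6)c(OCc6ccccc6)c4)[C@@H]3O)c2O[C@@H]1c1cc(OCc6ccccc6)c(OCc6ccccc6)c(OCc6ccccc6)c1)c1cc(OCc6ccccc6)c(OCc6ccccc6)c(OCc6ccccc6)c1 | intermediate
24 | eicosa-O-benzyl-8-bromo tetramer (bromine on C-8 of unit 1, free 3-OH in units 1, 3 and 4) | O=C(O[C@@H]1[C@@H](c2c(OCc6ccccc6)cc(OCc6ccccc6)c3c2O[C@H](c2ccc(OCc6ccccc6)c(OCc6ccccc6)c2)[C@H](O)[C@H]3c2c(OCc6ccccc6)cc(OCc6ccccc6)c3c2O[C@H](c2ccc(OCc6ccccc6)c(OCc6ccccc6)c2)[C@@H](O)C3)c2c(OCc6ccccc6)cc(OCc6ccccc6)c([C@H]3c4c(OCc6ccccc6)cc(OCc6ccccc6)c(Br)c4O[C@H](c4ccc(OCc6ccccc6)c(OCc6ccccc6)c4)[C@@H]3O)c2O[C@@H]1c1cc(OCc6ccccc6)c(OCc6ccccc6)c(OCc6ccccc6)c1)c1cc(OCc6ccccc6)c(OCc6ccccc6)c(OCc6ccccc6)c1 | intermediate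
25 | epicatechin-(4β→8)-epigallocatechin 3-O-gallate-(4β→8)-epicatechin-(4β→8)-catechin (CNP0332815.1) | O=C(O[C@@H]1[C@@H](c2c(O)cc(O)c3c2O[C@H](c2ccc(O)c(O)c2)[C@H](O)[C@H]3c2c(O)cc(O)c3c2O[C@H](c2ccc(O)c(O)c2)[C@@H](O)C3)c2c(O)cc(O)c([C@H]3c4c(O)cc(O)cc4O[C@H](c4ccc(O)c(O)c4)[C@@H]3O)c2O[C@@H]1c1cc(O)c(O)c(O)c1)c1cc(O)c(O)c(O)c1 | target

**Step count and risks**

Total: 16 steps. Longest linear sequence: 8 steps (3 → 4 → 7 → 8 → 9 → 12 → 13 → 24 → 25; steps 2, 3, 4, 5, 6, 7, 15, 16).

Steps most likely to fail: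

1. Step 6 (Proposed new method). What may go wrong: capture of the oxocarbenium ion by an arene before the ring closes, low torquoselectivity under the chiral counter-anion, or loss of a proton from the C-4 cation to a flav-3-ene. Fallback with known chemistry: it sets out from 16 (made in step 9), which is ionised with Yb(OTf)3 or Me3SiOTf in CH2Cl2 in the presence of an excess of 2; the flavan-4-yl cation of the natural epicatechin unit is attacked by C-8 of 2 anti to the 3-OH and gives 13 directly, where the route is rejoined. Unit 3 then comes from the chiral pool and steps 2 to 7 fall away. No compound outside the list is made on this way (none, F0).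

2. Step 14. What may go wrong: competing hydride abstraction at the doubly benzylic C-4 methine of unit 1 and slow oxidation of the hindered dimer. Fallback: the order of assembly is changed so that only monomers are oxidised. It sets out from 21, which with DDQ and 2-ethoxyethanol should give octa-O-benzyl-4β-(2-ethoxyethoxy)-epigallocatechin 3-O-gallate F1. Me3SiOTf coupling of this with an excess of 13 should give the protected trimer epigallocatechin 3-O-gallate-(4β→8)-epicatechin-(4β→8)-catechin F2. Coupling of the trimer at C-8 of its top unit with the bromo-capped monomer 17 comes back to the route at 24.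

3. Step 5. What may go wrong: slow C–O bond formation at copper with erosion of the alkene geometry, or thermal cleavage of the acid-labile acetal. Fallback: it sets out from 7 and bypasses steps 4 and 5. Boron–Wittig olefination with lithiated bis[(pinacolato)boryl]methane (lithium 2,2,6,6-tetramethylpiperidide, THF, −78 °C) should give the (E)-alkenyl pinacol boronate F3. Chan–Lam-type oxidative coupling of the boronate with pivalic acid (Cu(O2CCMe3)2, Et3N, 4 Å MS, air, CH2Cl2) comes back to the route at 9.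

**Further compounds**

F0 | step 6 | none | none
F1 | step 14 | octa-O-benzyl-4β-(2-ethoxyethoxy)-epigallocatechin 3-O-gallate | O=C(O[C@@H]1[C@@H](OCCOCC)c2c(OCc6ccccc6)cc(OCc6ccccc6)cc2O[C@@H]1c1cc(OCc6ccccc6)c(OCc6ccccc6)c(OCc6ccccc6)c1)c1cc(OCc6ccccc6)c(OCc6ccccc6)c(OCc6ccccc6)c1
F2 | step 14 | hexadeca-O-benzyl epigallocatechin 3-O-gallate-(4β→8)-epicatechin-(4β→8)-catechin | O=C(O[C@@H]1[C@@H](c2c(OCc6ccccc6)cc(OCc6ccccc6)c3c2O[C@H](c2ccc(OCc6ccccc6)c(OCc6ccccc6)c2)[C@H](O)[C@H]3c2c(OCc6ccccc6)cc(OCc6ccccc6)c3c2O[C@H](c2ccc(OCc6ccccc6)c(OCc6ccccc6)c2)[C@@H](O)C3)c2c(OCc6ccccc6)cc(OCc6ccccc6)cc2O[C@@H]1c1cc(OCc6ccccc6)c(OCc6ccccc6)c(OCc6ccccc6)c1)c1cc(OCc6ccccc6)c(OCc6ccccc6)c(OCc6ccccc6)c1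
F3 | step 5 | [3,4-bis(benzyloxy)phenyl]{3,5-bis(benzyloxy)-2-[(E)-2-(4,4,5,5-tetramethyl-1,3,2-dioxaborolan-2-yl)vinyl]phenoxy}methyl pivalate | CC1(C)OB(/C=C/c2c(OC(OC(=O)C(C)(C)C)c3ccc(OCc6ccccc6)c(OCc6ccccc6)c3)cc(OCc6ccccc6)cc2OCc6ccccc6)OC1(C)C
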